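**Retrosynthetic overview**
1. Target 35 ← hydroxymethylene ketone 34 (O-methylation) ← methyl ketone 33 (Claisen condensation with methyl formate).
2. 33 ← Δ11 allylic diol 30 (hydroxyl-directed dihydroxylation puts C11–OH on the congested face, then oxidation at C12) ← octalin 27 (Schenck ene reaction installs C13–OH and moves the alkene).
3. Rings A and B are closed together in one step: 27 ← trienone 26 by intramolecular Diels–Alder reaction (ring B from the tether, ring A from diene plus dienophile).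
4. 26 ← aldehyde 19 + propionyl imide 20: the key intermolecular aldol forms C5–C6; elimination then gives the E-enone dienophile.
5. 19 ← sulfone 16 + enal 4 (Julia–Kocienski); C9 from Sharpless epoxidation/hydride opening, C7 from Roche ester, C3 from (S)-2-methylbutanol.

Labels used below (target carbons): C1–C2 ethyl and C3 of the sec-butyl group; ring A = C4, C5, C6, C11, C12, C13; ring B = C6, C7, C8, C9, C10, C11; side chain C14(=O)–C15=C16–OMe.
Assumption: numbered compounds are substrates, coupling partners, intermediates and products; ordinary reagents are given on the Conditions and Reagents lines.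

**Route**

Step 1
Reactants: 1 (S)-2-methylbutan-1-ol
Product: 2 (S)-2-methylbutanal
Conditions: TEMPO (cat.), KBr (cat.), NaOCl, NaHCO3, CH2Cl2/H2O, 0 °C
Reagents that add atoms: none
Why: Anelli (TEMPO/hypochlorite) oxidation stops at the aldehyde under buffered two-phase conditions at 0 °C, so the chiral-pool stereocentre C3 is not epimerised.

Step 2
Reactants: 2 (S)-2-methylbutanal; 3 2-(triphenylphosphoranylidene)propanal
Product: 4 (S,E)-2,4-dimethylhex-2-enal
Conditions: CH2Cl2, 40 °C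
Reagents that add atoms: none
Why: Wittig olefination with a stabilised ylide gives the E-trisubstituted enal (future C13=C4 and C12) under neutral conditions that leave C3 untouched.

Step 3
Reactants: 5 methyl (S)-3-hydroxy-2-methylpropanoate
Product: 6 methyl (S)-3-[(tert-butyldiphenylsilyl)oxy]-2-methylpropanoate
Conditions: TBDPSCl, imidazole, DMF, 0 °C to rt
Reagents that add atoms: tert-butyl(chloro)diphenylsilane CC(C)(C)[Si](Cl)(c1ccccc1)c1ccccc1
Why: Silyl ether formation protects the future C6 oxygen; C7 comes from the chiral pool.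

Step 4
Reactants: 6 methyl (S)-3-[(tert-butyldiphenylsilyl)oxy]-2-methylpropanoate
Product: 7 (R)-3-[(tert-butyldiphenylsilyl)oxy]-2-methylpropan-1-ol
Conditions: LiBH4, MeOH (1 equiv), THF, 0 °C to rt
Reagents that add atoms: none
Why: Borohydride ester reduction gives the primary alcohol without touching the silyl ether or the stereocentre.

Step 5
Reactants: 7 (R)-3-[(tert-butyldiphenylsilyl)oxy]-2-methylpropan-1-ol
Product: 8 (S)-tert-butyl(3-iodo-2-methylpropoxy)diphenylsilane
Conditions: I2, PPh3, imidazole, CH2Cl2, 0 °C to rt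
Reagents that add atoms: iodine II
Why: Appel-type iodination converts the primary alcohol by SN2 at a carbon that is not stereogenic.

Step 6
Reactants: 8 (S)-tert-butyl(3-iodo-2-methylpropoxy)diphenylsilane
Product: 9 (R)-tert-butyl[(2-methylpent-4-yn-1-yl)oxy]diphenylsilane
Conditions: LiC≡CH·H2N(CH2)2NH2, DMSO, 5 °C to rt
Reagents that add atoms: lithium acetylide–ethylenediamine complex [Li+].[C-]#C.NCCN
Why: SN2 alkylation of acetylide by the primary iodide adds C9 and C10 as a terminal alkyne.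

Step 7
Reactants: 9 (R)-tert-butyl[(2-methylpent-4-yn-1-yl)oxy]diphenylsilane
Product: 11 (R,E)-6-[(tert-butyldiphenylsilyl)oxy]-3,5-dimethylhex-2-en-1-ol, via alkenyldimethylalane 10 (not isolated)
Conditions: AlMe3, Cp2ZrCl2 (0.25 equiv), CH2Cl2, 0 °C to rt; then n-BuLi, (CH2O)n, THF, −78 °C to rt
Reagents that add atoms: trimethylaluminium C[Al](C)C; paraformaldehyde (as formaldehyde) C=O
Why: Negishi zirconium-catalysed carboalumination adds methyl and aluminium syn across the alkyne with methyl on the internal carbon, and the derived ate complex traps formaldehyde with retention, which fixes the E-trisubstituted allylic alcohol.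

Step 8
Reactants: 11 (R,E)-6-[(tert-butyldiphenylsilyl)oxy]-3,5-dimethylhex-2-en-1-ol
Product: 12 [(2R,3R)-3-{(R)-3-[(tert-butyldiphenylsilyl)oxy]-2-methylpropyl}-3-methyloxiran-2-yl]methanol
Conditions: Ti(OiPr)4 (10 mol%), D-(−)-diethyl tartrate (13 mol%), t-BuOOH, 4 Å MS, CH2Cl2, −20 °C
Reagents that add atoms: tert-butyl hydroperoxide CC(C)(C)OO
Why: Sharpless asymmetric epoxidation of the E-trisubstituted allylic alcohol with the D-tartrate ligand gives the (2R,3R)-epoxide by reagent control, which sets the C9 carbinol configuration.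

Step 9
Reactants: 12 [(2R,3R)-3-{(R)-3-[(tert-butyldiphenylsilyl)oxy]-2-methylpropyl}-3-methyloxiran-2-yl]methanol
Product: 13 (3R,5R)-6-[(tert-butyldiphenylsilyl)oxy]-3,5-dimethylhexane-1,3-diol
Conditions: NaAlH2(OCH2CH2OMe)2, THF, 0 °C to rt
Reagents that add atoms: none
Why: Regioselective reductive opening of the 2,3-epoxy alcohol by intramolecular hydride delivery to C2 gives the 1,3-diol while the tertiary C9–O bond and its configuration are retained.

Step 10
Reactants: 13 (3R,5R)-6-[(tert-butyldiphenylsilyl)oxy]-3,5-dimethylhexane-1,3-diol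
Product: 14 (3R,5R)-6-[(tert-butyldiphenylsilyl)oxy]-3,5-dimethyl-1-[(1-phenyl-1H-tetrazol-5-yl)sulfanyl]hexan-3-ol
Conditions: 1-phenyl-1H-tetrazole-5-thiol, PPh3, DIAD, THF, 0 °C to rt
Reagents that add atoms: 1-phenyl-1H-tetrazole-5-thiol Sc1nnnn1-c1ccccc1
Why: Mitsunobu thioetherification takes place only at the primary hydroxyl (C11) because the tertiary alcohol cannot be displaced.

Step 11
Reactants: 14 (3R,5R)-6-[(tert-butyldiphenylsilyl)oxy]-3,5-dimethyl-1-[(1-phenyl-1H-tetrazol-5-yl)sulfanyl]hexan-3-ol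
Product: 15 5-{[(3R,5R)-3-[(tert-butyldimethylsilyl)oxy]-6-[(tert-butyldiphenylsilyl)oxy]-3,5-dimethylhexyl]sulfanyl}-1-phenyl-1H-tetrazole
Conditions: TBSOTf, 2,6-lutidine, CH2Cl2, 0 °C to rt
Reagents that add atoms: tert-butyldimethylsilyl triflate CC(C)(C)[Si](C)(C)OS(=O)(=O)C(F)(F)F
Why: Silyl triflate silylation is strong enough to protect the tertiary C9 hydroxyl, which must be masked before the later aldehyde, aldol and elimination steps.

Step 12
Reactants: 15 5-{[(3R,5R)-3-[(tert-butyldimethylsilyl)oxy]-6-[(tert-butyldiphenylsilyl)oxy]-3,5-dimethylhexyl]sulfanyl}-1-phenyl-1H-tetrazole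
Product: 16 5-{[(3R,5R)-3-[(tert-butyldimethylsilyl)oxy]-6-[(tert-butyldiphenylsilyl)oxy]-3,5-dimethylhexyl]sulfonyl}-1-phenyl-1H-tetrazole
Conditions: (NH4)6Mo7O24·4H2O (cat.), 30% H2O2, EtOH, 0 °C to rt
Reagents that add atoms: hydrogen peroxide OO
Why: Molybdate-catalysed sulfide-to-sulfone oxidation is chemoselective for sulfur and tolerates both silyl ethers.

Step 13
Reactants: 16 5-{[(3R,5R)-3-[(tert-butyldimethylsilyl)oxy]-6-[(tert-butyldiphenylsilyl)oxy]-3,5-dimethylhexyl]sulfonyl}-1-phenyl-1H-tetrazole; 4 (S,E)-2,4-dimethylhex-2-enal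
Product: 17 tert-butyl{[(2R,4S,6E,8E,10S)-4-[(tert-butyldimethylsilyl)oxy]-2,4,8,10-tetramethyldodeca-6,8-dien-1-yl]oxy}diphenylsilane
Conditions: KN(SiMe3)2, DME, −60 °C; then 4, −60 °C to rt
Reagents that add atoms: none
Why: Julia–Kocienski olefination of an alkyl phenyltetrazolyl sulfone with an enal gives the new C11=C12 bond E-selectively (addition, Smiles rearrangement, anti elimination) and so completes the E,E-diene.

Step 14
Reactants: 17 tert-butyl{[(2R,4S,6E,8E,10S)-4-[(tert-butyldimethylsilyl)oxy]-2,4,8,10-tetramethyldodeca-6,8-dien-1-yl]oxy}diphenylsilane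
Product: 18 (2R,4S,6E,8E,10S)-4-[(tert-butyldimethylsilyl)oxy]-2,4,8,10-tetramethyldodeca-6,8-dien-1-ol
Conditions: Bu4NF (1.2 equiv), AcOH (1.2 equiv), THF, 0 °C to rt
Reagents that add atoms: none
Why: Buffered fluoride desilylation cleaves the unhindered primary silyl ether much faster than the tertiary TBS ether.

Step 15
Reactants: 18 (2R,4S,6E,8E,10S)-4-[(tert-butyldimethylsilyl)oxy]-2,4,8,10-tetramethyldodeca-6,8-dien-1-ol
Product: 19 (2R,4S,6E,8E,10S)-4-[(tert-butyldimethylsilyl)oxy]-2,4,8,10-tetramethyldodeca-6,8-dienal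
Conditions: Dess–Martin periodinane, NaHCO3, CH2Cl2, 0 °C to rt
Reagents that add atoms: none
Why: Buffered Dess–Martin oxidation gives the α-methyl aldehyde (C6) without epimerising C7 or disturbing the diene.

Step 16
Reactants: 19 (2R,4S,6E,8E,10S)-4-[(tert-butyldimethylsilyl)oxy]-2,4,8,10-tetramethyldodeca-6,8-dienal; 20 (S)-4-benzyl-3-propanoyloxazolidin-2-one
Product: 22 (S)-4-benzyl-3-[(2S,3R,4R,6S,8E,10E,12S)-6-[(tert-butyldimethylsilyl)oxy]-3-hydroxy-2,4,6,10,12-pentamethyltetradeca-8,10-dienoyl]oxazolidin-2-one, via Z-boron enolate 21 (not isolated)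
Conditions: Bu2BOTf, iPr2NEt, CH2Cl2, 0 °C; then 19, −78 to 0 °C; then pH 7 buffer, MeOH, 30% H2O2, 0 °C
Reagents that add atoms: none
Why: The Evans syn-aldol reaction joins the two fragments at C5–C6 through a Zimmerman–Traxler chair from the Z-boron enolate, the auxiliary fixing the 2,3-syn product (matched with the aldehyde's anti-Felkin preference), so a single defined precursor of the enone is obtained although both new centres are removed in step 19.

Step 17
Reactants: 22 (S)-4-benzyl-3-[(2S,3R,4R,6S,8E,10E,12S)-6-[(tert-butyldimethylsilyl)oxy]-3-hydroxy-2,4,6,10,12-pentamethyltetradeca-8,10-dienoyl]oxazolidin-2-one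
Product: 23 (2S,3R,4R,6S,8E,10E,12S)-6-[(tert-butyldimethylsilyl)oxy]-3-hydroxy-N-methoxy-N,2,4,6,10,12-hexamethyltetradeca-8,10-dienamide
Conditions: MeONHMe·HCl, AlMe3, THF, −20 to 0 °C
Reagents that add atoms: N,O-dimethylhydroxylamine hydrochloride CNOC.Cl
Why: Aluminium amide transamination of the β-hydroxy imide (Weinreb amide formation) is assisted by the free β-hydroxyl and releases the auxiliary.

Step 18
Reactants: 23 (2S,3R,4R,6S,8E,10E,12S)-6-[(tert-butyldimethylsilyl)oxy]-3-hydroxy-N-methoxy-N,2,4,6,10,12-hexamethyltetradeca-8,10-dienamide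
Product: 24 (3S,4R,5R,7S,9E,11E,13S)-7-[(tert-butyldimethylsilyl)oxy]-4-hydroxy-3,5,7,11,13-pentamethylpentadeca-9,11-dien-2-one
Conditions: MeMgBr (3 equiv), THF, −20 to 0 °C
Reagents that add atoms: methylmagnesium bromide C[Mg]Br
Why: Weinreb ketone synthesis stops at the methyl ketone (C14, C15) because the chelated tetrahedral intermediate survives until work-up.

Step 19
Reactants: 24 (3S,4R,5R,7S,9E,11E,13S)-7-[(tert-butyldimethylsilyl)oxy]-4-hydroxy-3,5,7,11,13-pentamethylpentadeca-9,11-dien-2-one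
Product: 26 (3E,5R,7S,9E,11E,13S)-7-[(tert-butyldimethylsilyl)oxy]-3,5,7,11,13-pentamethylpentadeca-3,9,11-trien-2-one, via mesylate 25 (not isolated)
Conditions: MsCl, Et3N (5 equiv), CH2Cl2, 0 °C to 40 °C
Reagents that add atoms: none
Why: Mesylation followed by E1cB elimination through the ketone enolate gives the conjugated enone with the thermodynamically favoured E geometry, which completes the aldol condensation.

Step 20
Reactants: 26 (3E,5R,7S,9E,11E,13S)-7-[(tert-butyldimethylsilyl)oxy]-3,5,7,11,13-pentamethylpentadeca-3,9,11-trien-2-one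
Product: 27 trans-fused Δ12-octalin methyl ketone (C5 acetyl; C9 OTBS; C11–H trans to C6–H)
Conditions: toluene (0.01 M), BHT (cat.), 110 °C, sealed tube
Reagents that add atoms: none
Why: The intramolecular Diels–Alder reaction proceeds through the chair-like tether that keeps the C7 and C9 methyl groups equatorial with the acetyl group endo, so the E,E-diene and E-dienophile geometries are translated into C4, C5, C6 and the trans ring fusion at C11 in one step.

Step 21
Reactants: 27 trans-fused Δ12-octalin methyl ketone (C5 acetyl; C9 OTBS; C11–H trans to C6–H)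
Product: 29 Δ11-octalin C13 tertiary allylic alcohol (C9 OTBS), via allylic hydroperoxide 28 (not isolated)
Conditions: O2, tetraphenylporphyrin (cat.), visible light, CH2Cl2, −20 °C; then PPh3, −20 °C to rt
Reagents that add atoms: oxygen O=O
Why: The Schenck ene reaction of singlet oxygen removes the axial ring-fusion hydrogen at C11 and places oxygen on C13 suprafacially on the same face (that of the C5 methyl), so C13 is set as in the target while the alkene moves to C11=C12; phosphine reduction gives the alcohol.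

Step 22
Reactants: 29 Δ11-octalin C13 tertiary allylic alcohol (C9 OTBS)
Product: 30 Δ11-octalin C9/C13-diol
Conditions: Bu4NF, THF, 50 °C
Reagents that add atoms: none
Why: Fluoride desilylation under basic, non-ionising conditions frees the axial C9 hydroxyl without disturbing the tertiary allylic alcohol.

Step 23
Reactants: 30 Δ11-octalin C9/C13-diol
Product: 32 C9/C11/C12/C13-tetraol (all four hydroxyls on the same face), via osmate ester 31 (not isolated)
Conditions: OsO4 (1.1 equiv), TMEDA (1.2 equiv), CH2Cl2, −78 °C; then aq. Na2SO3, THF, 60 °C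
Reagents that add atoms: osmium tetroxide O=[Os](=O)(=O)=O
Why: In the Donohoe hydroxyl-directed dihydroxylation the OsO4–TMEDA complex is hydrogen-bonded to the pseudoaxial C13 and axial C9 hydroxyls and is therefore delivered to their face of the C11=C12 alkene, which sets the C11 tertiary alcohol trans to C6–H against the steric bias.

Step 24
Reactants: 32 C9/C11/C12/C13-tetraol (all four hydroxyls on the same face)
Product: 33 (2S,3R,4S,4aR,5R,7R,8aR)-4-acetyl-3-[(S)-butan-2-yl]-2,7,8a-trihydroxy-2,4,5,7-tetramethyloctahydronaphthalen-1(2H)-one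
Conditions: SO3·pyridine, DMSO, iPr2NEt, CH2Cl2, 0 °C to rt
Reagents that add atoms: none
Why: Parikh–Doering oxidation converts the only secondary alcohol (C12) into the ketone without cleaving the flanking tertiary glycol units.

Step 25
Reactants: 33 (2S,3R,4S,4aR,5R,7R,8aR)-4-acetyl-3-[(S)-butan-2-yl]-2,7,8a-trihydroxy-2,4,5,7-tetramethyloctahydronaphthalen-1(2H)-one
Product: 34 (2S,3R,4S,4aR,5R,7R,8aR)-3-[(S)-butan-2-yl]-2,7,8a-trihydroxy-4-[(Z)-3-hydroxyprop-2-enoyl]-2,4,5,7-tetramethyloctahydronaphthalen-1(2H)-one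
Conditions: LiN(SiMe3)2 (5 equiv), THF, −78 °C; then HCO2Me (10 equiv), −78 to 0 °C; aq. NH4Cl
Reagents that add atoms: methyl formate COC=O
Why: Crossed Claisen condensation with methyl formate can occur only at the acetyl methyl group (C15), because the C12 ketone is flanked by two fully substituted carbons and cannot enolise.

Step 26
Reactants: 34 (2S,3R,4S,4aR,5R,7R,8aR)-3-[(S)-butan-2-yl]-2,7,8a-trihydroxy-4-[(Z)-3-hydroxyprop-2-enoyl]-2,4,5,7-tetramethyloctahydronaphthalen-1(2H)-one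
Product: 35 (2S,3R,4S,4aR,5R,7R,8aR)-3-[(S)-butan-2-yl]-2,7,8a-trihydroxy-4-[(E)-3-methoxyprop-2-enoyl]-2,4,5,7-tetramethyloctahydronaphthalen-1(2H)-one
Conditions: Me3SiCHN2, MeOH/toluene (1:4), 0 °C to rt
Reagents that add atoms: trimethylsilyldiazomethane C[Si](C)(C)C=[N+]=[N-]
Why: O-Methylation of the acidic enol of the β-keto aldehyde with the diazomethane surrogate gives the vinylogous ester, which settles as the more stable E isomer, while the tertiary alcohols are not acidic enough to react.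

**Compound list**
1 | (S)-2-methylbutan-1-ol | CC[C@H](C)CO | starting material
2 | (S)-2-methylbutanal | CC[C@H](C)C=O | intermediate
3 | 2-(triphenylphosphoranylidene)propanal | CC(C=O)=P(c1ccccc1)(c1ccccc1)c1ccccc1 | starting material
4 | (S,E)-2,4-dimethylhex-2-enal | CC[C@H](C)/C=C(\C)C=O | intermediate
5 | methyl (S)-3-hydroxy-2-methylpropanoate (Roche ester) | COC(=O)[C@@H](C)CO | starting material
6 | methyl (S)-3-[(tert-butyldiphenylsilyl)oxy]-2-methylpropanoate | COC(=O)[C@@H](C)CO[Si](c1ccccc1)(c1ccccc1)C(C)(C)C | intermediate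
7 | (R)-3-[(tert-butyldiphenylsilyl)oxy]-2-methylpropan-1-ol | OC[C@@H](C)CO[Si](c1ccccc1)(c1ccccc1)C(C)(C)C | intermediate
8 | (S)-tert-butyl(3-iodo-2-methylpropoxy)diphenylsilane | IC[C@@H](C)CO[Si](c1ccccc1)(c1ccccc1)C(C)(C)C | intermediate
9 | (R)-tert-butyl[(2-methylpent-4-yn-1-yl)oxy]diphenylsilane | C#CC[C@@H](C)CO[Si](c1ccccc1)(c1ccccc1)C(C)(C)C | intermediate
10 | (R,E)-{5-[(tert-butyldiphenylsilyl)oxy]-2,4-dimethylpent-1-en-1-yl}dimethylalane (not isolated) | C[Al](C)/C=C(\C)C[C@@H](C)CO[Si](c1ccccc1)(c1ccccc1)C(C)(C)C | intermediate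
11 | (R,E)-6-[(tert-butyldiphenylsilyl)oxy]-3,5-dimethylhex-2-en-1-ol | OC/C=C(\C)C[C@@H](C)CO[Si](c1ccccc1)(c1ccccc1)C(C)(C)C | intermediate
12 | [(2R,3R)-3-{(R)-3-[(tert-butyldiphenylsilyl)oxy]-2-methylpropyl}-3-methyloxiran-2-yl]methanol | OC[C@H]1O[C@]1(C)C[C@@H](C)CO[Si](c1ccccc1)(c1ccccc1)C(C)(C)C | intermediate
13 | (3R,5R)-6-[(tert-butyldiphenylsilyl)oxy]-3,5-dimethylhexane-1,3-diol | OCC[C@](C)(O)C[C@@H](C)CO[Si](c1ccccc1)(c1ccccc1)C(C)(C)C | intermediate
14 | (3R,5R)-6-[(tert-butyldiphenylsilyl)oxy]-3,5-dimethyl-1-[(1-phenyl-1H-tetrazol-5-yl)sulfanyl]hexan-3-ol | c1ccccc1-n1nnnc1SCC[C@](C)(O)C[C@@H](C)CO[Si](c1ccccc1)(c1ccccc1)C(C)(C)C | intermediate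
15 | 5-{[(3R,5R)-3-[(tert-butyldimethylsilyl)oxy]-6-[(tert-butyldiphenylsilyl)oxy]-3,5-dimethylhexyl]sulfanyl}-1-phenyl-1H-tetrazole | c1ccccc1-n1nnnc1SCC[C@](C)(O[Si](C)(C)C(C)(C)C)C[C@@H](C)CO[Si](c1ccccc1)(c1ccccc1)C(C)(C)C | intermediate
16 | 5-{[(3R,5R)-3-[(tert-butyldimethylsilyl)oxy]-6-[(tert-butyldiphenylsilyl)oxy]-3,5-dimethylhexyl]sulfonyl}-1-phenyl-1H-tetrazole | c1ccccc1-n1nnnc1S(=O)(=O)CC[C@](C)(O[Si](C)(C)C(C)(C)C)C[C@@H](C)CO[Si](c1ccccc1)(c1ccccc1)C(C)(C)C | intermediate
17 | tert-butyl{[(2R,4S,6E,8E,10S)-4-[(tert-butyldimethylsilyl)oxy]-2,4,8,10-tetramethyldodeca-6,8-dien-1-yl]oxy}diphenylsilane | CC[C@H](C)/C=C(C)/C=C/C[C@](C)(O[Si](C)(C)C(C)(C)C)C[C@@H](C)CO[Si](c1ccccc1)(c1ccccc1)C(C)(C)C | intermediate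
18 | (2R,4S,6E,8E,10S)-4-[(tert-butyldimethylsilyl)oxy]-2,4,8,10-tetramethyldodeca-6,8-dien-1-ol | CC[C@H](C)/C=C(C)/C=C/C[C@](C)(O[Si](C)(C)C(C)(C)C)C[C@@H](C)CO | intermediate
19 | (2R,4S,6E,8E,10S)-4-[(tert-butyldimethylsilyl)oxy]-2,4,8,10-tetramethyldodeca-6,8-dienal | CC[C@H](C)/C=C(C)/C=C/C[C@](C)(O[Si](C)(C)C(C)(C)C)C[C@@H](C)C=O | intermediate
20 | (S)-4-benzyl-3-propanoyloxazolidin-2-one | CCC(=O)N1[C@@H](Cc2ccccc2)COC1=O | starting material
21 | dibutylboron (Z)-enolate of 20 (not isolated) | C/C=C(\OB(CCCC)CCCC)N1[C@@H](Cc2ccccc2)COC1=O | intermediate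
22 | (S)-4-benzyl-3-[(2S,3R,4R,6S,8E,10E,12S)-6-[(tert-butyldimethylsilyl)oxy]-3-hydroxy-2,4,6,10,12-pentamethyltetradeca-8,10-dienoyl]oxazolidin-2-one | CC[C@H](C)/C=C(C)/C=C/C[C@](C)(O[Si](C)(C)C(C)(C)C)C[C@@H](C)[C@@H](O)[C@H](C)C(=O)N1[C@@H](Cc2ccccc2)COC1=O | intermediate
23 | (2S,3R,4R,6S,8E,10E,12S)-6-[(tert-butyldimethylsilyl)oxy]-3-hydroxy-N-methoxy-N,2,4,6,10,12-hexamethyltetradeca-8,10-dienamide | CC[C@H](C)/C=C(C)/C=C/C[C@](C)(O[Si](C)(C)C(C)(C)C)C[C@@H](C)[C@@H](O)[C@H](C)C(=O)N(C)OC | intermediate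
24 | (3S,4R,5R,7S,9E,11E,13S)-7-[(tert-butyldimethylsilyl)oxy]-4-hydroxy-3,5,7,11,13-pentamethylpentadeca-9,11-dien-2-one | CC[C@H](C)/C=C(C)/C=C/C[C@](C)(O[Si](C)(C)C(C)(C)C)C[C@@H](C)[C@@H](O)[C@H](C)C(C)=O | intermediate
25 | 4-O-methanesulfonate of 24 (not isolated) | CC[C@H](C)/C=C(C)/C=C/C[C@](C)(O[Si](C)(C)C(C)(C)C)C[C@@H](C)[C@@H](OS(C)(=O)=O)[C@H](C)C(C)=O | intermediate
26 | (3E,5R,7S,9E,11E,13S)-7-[(tert-butyldimethylsilyl)oxy]-3,5,7,11,13-pentamethylpentadeca-3,9,11-trien-2-one | CC[C@H](C)/C=C(C)/C=C/C[C@](C)(O[Si](C)(C)C(C)(C)C)C[C@@H](C)/C=C(\C)C(C)=O | intermediate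
27 | trans-fused Δ12-octalin methyl ketone: C4 sec-butyl, C5 methyl/acetyl, C7 methyl, C9 methyl/OTBS, C12=C13(Me) alkene, C4/C5/C6/C7/C9 as in the target, C11–H trans to C6–H | CC[C@H](C)[C@@H]1[C@](C)(C(C)=O)[C@H]2[C@H](C)C[C@@](C)(O[Si](C)(C)C(C)(C)C)C[C@@H]2C=C1C | intermediate
28 | C13 tertiary allylic hydroperoxide of 27 with C11=C12 alkene, OOH on the face of the C5 methyl (not isolated) | CC[C@H](C)[C@@H]1[C@](C)(C(C)=O)[C@H]2[C@H](C)C[C@@](C)(O[Si](C)(C)C(C)(C)C)CC2=C[C@@]1(C)OO | intermediate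
29 | Δ11-octalin C13 tertiary allylic alcohol, C9 OTBS (C13 as in the target) | CC[C@H](C)[C@@H]1[C@](C)(C(C)=O)[C@H]2[C@H](C)C[C@@](C)(O[Si](C)(C)C(C)(C)C)CC2=C[C@@]1(C)O | intermediate
30 | Δ11-octalin C9/C13-diol | CC[C@H](C)[C@@H]1[C@](C)(C(C)=O)[C@H]2[C@H](C)C[C@@](C)(O)CC2=C[C@@]1(C)O | intermediate
31 | cyclic C11/C12 osmate ester of 30, TMEDA bound to osmium (not isolated) | CC[C@H](C)[C@@H]1[C@](C)(C(C)=O)[C@H]2[C@H](C)C[C@@](C)(O)C[C@@]23O[Os](=O)(=O)O[C@H]3[C@@]1(C)O.CN(C)CCN(C)C | intermediate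
32 | C9/C11/C12/C13-tetraol, C11–OH, C12–OH and C13–OH mutually cis and on the face of the C9–OH | CC[C@H](C)[C@@H]1[C@](C)(C(C)=O)[C@H]2[C@H](C)C[C@@](C)(O)C[C@]2(O)[C@@H](O)[C@@]1(C)O | intermediate
33 | (2S,3R,4S,4aR,5R,7R,8aR)-4-acetyl-3-[(S)-butan-2-yl]-2,7,8a-trihydroxy-2,4,5,7-tetramethyloctahydronaphthalen-1(2H)-one | CC[C@H](C)[C@@H]1[C@](C)(C(C)=O)[C@H]2[C@H](C)C[C@@](C)(O)C[C@]2(O)C(=O)[C@@]1(C)O | intermediate
34 | (2S,3R,4S,4aR,5R,7R,8aR)-3-[(S)-butan-2-yl]-2,7,8a-trihydroxy-4-[(Z)-3-hydroxyprop-2-enoyl]-2,4,5,7-tetramethyloctahydronaphthalen-1(2H)-one (enol form of the β-keto aldehyde) | CC[C@H](C)[C@@H]1[C@](C)(C(=O)/C=C\O)[C@H]2[C@H](C)C[C@@](C)(O)C[C@]2(O)C(=O)[C@@]1(C)O | intermediate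
35 | (2S,3R,4S,4aR,5R,7R,8aR)-3-[(S)-butan-2-yl]-2,7,8a-trihydroxy-4-[(E)-3-methoxyprop-2-enoyl]-2,4,5,7-tetramethyloctahydronaphthalen-1(2H)-one | CC[C@H](C)[C@@H]1[C@](C)(C(=O)/C=C/OC)[C@H]2[C@H](C)C[C@@](C)(O)C[C@]2(O)C(=O)[C@@]1(C)O | target

**Totals and risks**
Total step count: 26. Longest linear sequence: 24 steps (steps 3–26, from Roche ester 5); the enal branch (steps 1–2) joins at step 13.

Steps most likely to fail:

Step 21 (Schenck ene reaction). Hydrogen abstraction from the C13 methyl group competes with abstraction of the C11–H, so a large share of exocyclic-alkene isomers is possible. The fallback is an ionic sequence that sets out from 27. N-Bromosuccinimide in aqueous THF should give, by Markovnikov and trans-diaxial opening of the bromonium ion, the C12 axial bromide with the C13 axial tertiary alcohol, bromohydrin F1. Me3SiOTf/2,6-lutidine then masks the tertiary hydroxyl (so that base cannot close an epoxide) to give trimethylsilyl ether F2. DBU in toluene at 110 °C effects anti-periplanar E2 loss of HBr across C11–H/C12–Br, the only β-hydrogen available, to give Δ11 silyl ether F3. Bu4NF as in step 22 removes both silyl groups, and the sequence comes back to the route at diol 30.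

Step 23 (directed dihydroxylation). The face that must be attacked carries the axial C5 methyl group, and osmylation may be slow or go to the other face. The fallback sets out from 30. VO(acac)2/t-BuOOH epoxidation is far less demanding sterically and is delivered by the same two hydroxyls, giving epoxy diol F4 with the oxirane on the required face. Acid-catalysed trans-diaxial opening (aq. HClO4, THF) by water at the secondary carbon C12 gives C12-epimeric tetraol F5, in which C11–OH keeps the required configuration. The regiochemistry of this opening (C12 rather than tertiary C11) is the weak point of the fallback. Parikh–Doering oxidation as in step 24 erases C12 and comes back to the route at ketone 33.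

Step 25 (Claisen formylation). The substrate carries three free tertiary alkoxides and two α-ketol units under strongly basic conditions. The fallback sets out from 33. Heating with tert-butoxybis(dimethylamino)methane in toluene at 80 °C (neutral aminomethylenation of the acetyl group) gives enaminone F6. Acid-catalysed exchange in methanol (TsOH·H2O, MeOH, rt) replaces dimethylamine by methoxide and comes back to the route directly at target 35.

**Further compounds**
F1 | step 21 | bromohydrin of 27: C12 axial bromide trans to C13 tertiary alcohol, C9 OTBS | CC[C@H](C)[C@@H]1[C@](C)(C(C)=O)[C@H]2[C@H](C)C[C@@](C)(O[Si](C)(C)C(C)(C)C)C[C@@H]2[C@H](Br)[C@@]1(C)O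
F2 | step 21 | C13 trimethylsilyl ether of F1 | CC[C@H](C)[C@@H]1[C@](C)(C(C)=O)[C@H]2[C@H](C)C[C@@](C)(O[Si](C)(C)C(C)(C)C)C[C@@H]2[C@H](Br)[C@@]1(C)O[Si](C)(C)C
F3 | step 21 | Δ11-octalin with C13 OSiMe3 and C9 OTBS | CC[C@H](C)[C@@H]1[C@](C)(C(C)=O)[C@H]2[C@H](C)C[C@@](C)(O[Si](C)(C)C(C)(C)C)CC2=C[C@@]1(C)O[Si](C)(C)C
F4 | step 23 | C11/C12 epoxide of 30 on the face of the C9 and C13 hydroxyls | CC[C@H](C)[C@@H]1[C@](C)(C(C)=O)[C@H]2[C@H](C)C[C@@](C)(O)C[C@@]23O[C@H]3[C@@]1(C)O
F5 | step 23 | C12 epimer of tetraol 32 (C12–OH trans to C11–OH and C13–OH) | CC[C@H](C)[C@@H]1[C@](C)(C(C)=O)[C@H]2[C@H](C)C[C@@](C)(O)C[C@]2(O)[C@H](O)[C@@]1(C)O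
F6 | step 25 | (E)-3-(dimethylamino)prop-2-enoyl analogue of 33 (enaminone) | CC[C@H](C)[C@@H]1[C@](C)(C(=O)/C=C/N(C)C)[C@H]2[C@H](C)C[C@@](C)(O)C[C@]2(O)C(=O)[C@@]1(C)O
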